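**Plan**
1. Cuts: C12–C13 (sp3–sp2 coupling) and C11=C12 (methylenation) remove the diene; H and OH are taken off C5/C6 to leave a C5=C6 olefin; ring B is opened at C9–C10 while O–C6 is re-closed, which turns it into a δ-lactone; the lactone is cut at C8–C9 and C6–C7, ring A at C5–C6.
2. Enabling feature: C6–O, the C8 carbinol with its methyl, and C9–C11 of ring B are the atoms of a 4-hydroxy-4-methyl δ-lactone whose ring oxygen sits on C6, allylic to a ring A C5=C10 olefin. Its enol form C9=C11(O)–O–C6–C5=C10 is a 1,5-diene bridged by C7–C8.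
3. Forward: ring A enal 10 (steps 1–7), lactone 16 (steps 8–11), ring B by contraction of the lactone (step 12), C5–H/C6–OH (step 13), side chain and acetate (steps 14–17), desilylation (step 18).
4. Stereochemistry: C4 from an auxiliary-controlled methylation; the lactone C6 from reagent-controlled methallylboration; C8 by 1,3-induction in a samarium-chelated Reformatsky closure; C10 and C9 by transfer from C6 and C8 through the boat [3,3] shift; C5 and C6 by syn hydroboration opposite the angular methyl.

Key step: step 12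

Numbering: labdane locants are used throughout (decalin C1–C10; C11 on C9; C17 = methyl on C8; C18 = CH2O on C4; C20 = methyl on C10). TBS = tert-butyldimethylsilyl.

Assumption: in the valine tert-butyl ester enamine alkylation run in toluene with HMPA, the electrophile is taken to enter on the face syn to the isopropyl group, so the D-valine auxiliary gives the (S)-keto ester 5; if the sense proves opposite, the L-valine ester is used under the same conditions.

**Step 1**
Reactants: 1 methyl 2-oxocyclohexane-1-carboxylate; 2 D-valine tert-butyl ester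
Product: 3 methyl 2-{[(2R)-1-tert-butoxy-3-methyl-1-oxobutan-2-yl]amino}cyclohex-1-ene-1-carboxylate
Conditions: BF3·OEt2 (cat.), toluene, reflux, Dean–Stark trap
Reagents that add atoms: none
Why: Acid-catalysed condensation of the ketone with the primary amine gives the hydrogen-bonded enamino ester (vinylogous carbamate formation), water being removed azeotropically.

**Step 2**
Reactants: 3 enamino ester
Product: 5 methyl (1S)-1-methyl-2-oxocyclohexane-1-carboxylate, via alkylated imine 4 (not isolated)
Conditions: LiN(iPr)2, toluene, −78 °C; HMPA; MeI, −78 to −55 °C; then 1 M HCl, rt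
Reagents that add atoms: iodomethane, CI; water, O
Why: Auxiliary-controlled alkylation of a lithio-enamine in which lithium is chelated by N and both ester carbonyls, so MeI enters C1 on one face (see assumption) and sets the quaternary centre (future C4) as S; acid hydrolysis of imine 4 releases the keto ester and the auxiliary.

**Step 3**
Reactants: 5 methyl (1S)-1-methyl-2-oxocyclohexane-1-carboxylate
Product: 6 methyl (1S)-1,3-dimethyl-2-oxocyclohexane-1-carboxylate (both C3 epimers)
Conditions: LiN(iPr)2, THF, −78 °C; MeI, −78 to 0 °C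
Reagents that add atoms: iodomethane, CI
Why: Kinetic enolate alkylation at C3, the only enolisable position; the new centre is left uncontrolled because it becomes sp2 in step 4.

**Step 4**
Reactants: 6 methyl (1S)-1,3-dimethyl-2-oxocyclohexane-1-carboxylate
Product: 7 methyl (1S)-1,3-dimethyl-2-(trifluoromethanesulfonyloxy)cyclohex-2-ene-1-carboxylate
Conditions: KN(SiMe3)2, THF, −78 °C; PhNTf2, −78 to 0 °C
Reagents that add atoms: N-phenylbis(trifluoromethanesulfonimide), O=S(=O)(N(c1ccccc1)S(=O)(=O)C(F)(F)F)C(F)(F)F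
Why: Enol triflate formation; the single α-hydrogen gives the tetrasubstituted potassium enolate, which is sulfonylated on oxygen as other 2,2,6-trisubstituted cyclohexanones are.

**Step 5**
Reactants: 7 enol triflate ester
Product: 8 (6R)-6-(hydroxymethyl)-2,6-dimethylcyclohex-1-en-1-yl trifluoromethanesulfonate
Conditions: iBu2AlH, CH2Cl2, −78 to 0 °C; aq. potassium sodium tartrate
Reagents that add atoms: none
Why: Hydride reduction of the neopentyl ester to the primary alcohol; enol triflates are inert to iBu2AlH at these temperatures and the quaternary centre is not touched.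

**Step 6**
Reactants: 8 hydroxy enol triflate
Product: 9 (6R)-6-[(tert-butyldimethylsilyloxy)methyl]-2,6-dimethylcyclohex-1-en-1-yl trifluoromethanesulfonate
Conditions: t-BuMe2SiCl, imidazole, DMF, rt
Reagents that add atoms: tert-butyldimethylsilyl chloride, CC(C)(C)[Si](C)(C)Cl
Why: Standard silylation of a primary alcohol; the ether has to last through step 17 and is removed last.

**Step 7**
Reactants: 9 silyl ether enol triflate
Product: 10 (6S)-6-[(tert-butyldimethylsilyloxy)methyl]-2,6-dimethylcyclohex-1-ene-1-carbaldehyde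
Conditions: Pd(PPh3)4 (cat.), LiCl, CO (1 atm), Bu3SnH (slow addition), THF, 50 °C
Reagents that add atoms: carbon monoxide, [C-]#[O+]
Why: Palladium-catalysed reductive carbonylation of an enol triflate (oxidative addition to zerovalent palladium, CO insertion, hydride transfer from tin, reductive elimination) installs C6 as the aldehyde; slow hydride addition suppresses direct reduction.

**Step 8**
Reactants: 10 ring A enal; 11 2-methylallylmagnesium chloride
Product: 12 (1R)-1-[(6S)-6-[(tert-butyldimethylsilyloxy)methyl]-2,6-dimethylcyclohex-1-en-1-yl]-3-methylbut-3-en-1-ol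
Conditions: (+)-Ipc2BOMe (from (−)-α-pinene), 11, Et2O, −78 °C to rt; then 10, −78 °C; NaOH, H2O2
Reagents that add atoms: none
Why: Brown allylboration through a six-membered chair (Zimmerman–Traxler) transition state; the isopinocampheyl groups direct the methallyl unit to the Re face of the aldehyde, which sets C6 as R independently of the remote C4 centre.

**Step 9**
Reactants: 12 homoallylic alcohol
Product: 13 (4R)-4-hydroxy-4-[(6S)-6-[(tert-butyldimethylsilyloxy)methyl]-2,6-dimethylcyclohex-1-en-1-yl]butan-2-one
Conditions: OsO4 (cat.), NaIO4, 2,6-lutidine, dioxane–H2O, rt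
Reagents that add atoms: sodium periodate, [Na+].[O-]I(=O)(=O)=O
Why: Lemieux–Johnson oxidation; OsO4 dihydroxylates the unhindered 1,1-disubstituted olefin and not the tetrasubstituted ring olefin next to a quaternary carbon, periodate cleaves the diol to the methyl ketone, and the lutidine buffer protects the β-hydroxy ketone from dehydration.

**Step 10**
Reactants: 13 β-hydroxy ketone; 14 bromoacetyl bromide
Product: 15 (1R)-3-oxo-1-[(6S)-6-[(tert-butyldimethylsilyloxy)methyl]-2,6-dimethylcyclohex-1-en-1-yl]butyl bromoacetate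
Conditions: pyridine, CH2Cl2, −78 to −20 °C
Reagents that add atoms: none
Why: O-acylation of the secondary alcohol by the acid bromide; mild base and low temperature avoid E1cB loss of the β-acyloxy group.

**Step 11**
Reactants: 15 β-(bromoacetoxy) ketone
Product: 16 (4S,6R)-4-hydroxy-4-methyl-6-[(6S)-6-[(tert-butyldimethylsilyloxy)methyl]-2,6-dimethylcyclohex-1-en-1-yl]oxan-2-one
Conditions: SmI2 (2.2 equiv), THF, −78 °C; aq. NH4Cl
Reagents that add atoms: none
Why: Samarium diiodide-mediated intramolecular Reformatsky reaction; reduction of the C–Br bond gives a trivalent samarium enolate chelated to the ketone, and in the resulting bicyclic chair the C6 alkenyl group is equatorial while the C8 oxygen is held axial by the metal, so the C8 methyl ends cis to the alkenyl group (4S, 1,3-induction).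

**Step 12**
Reactants: 16 hydroxy lactone
Product: 19 (1R,2S,5S,8aS)-5-[(tert-butyldimethylsilyloxy)methyl]-2-hydroxy-2,5,8a-trimethyl-1,2,3,5,6,7,8,8a-octahydronaphthalene-1-carboxylic acid, via bis-silyl ketene acetal 17 (not isolated), via bis-silyl ester 18 (not isolated)
Conditions: LiN(iPr)2 (2.3 equiv), THF, −78 °C; Me3SiCl/Et3N, −78 °C to rt; toluene, 100 °C; then 1 M HCl, THF, 0 °C
Reagents that add atoms: none
Why: Ireland–Claisen rearrangement of a lactone silyl ketene acetal (the ring-contracting ester-enolate [3,3] shift known for 6-alkenyl δ-lactones): the alkoxide–enolate of 16 is silylated on both oxygens and the C9=C11(OSiMe3)–O–C6–C5=C10 diene of 17 shifts suprafacially, C9–C10 forming as C6–O breaks. Ring B closes by this single bond through a six-membered boat transition state bridged by C7–C8 (bicyclo[2.2.2]octane-like, the only geometry the tether allows), so the closure is sigmatropic and not an exo or endo ring closure. C10 is controlled by C6, because the departing oxygen and the incoming C9 lie on the same face of the C5=C10 olefin, so (6R) gives (10S) in 19. C9 is controlled by the bridge, which forces the carboxyl carbon C11 away from the C10 methyl and to the side of the C8 oxygen, while the C8 methyl (cis to the alkenyl group in 16) ends trans to C11. The step needs O-silylation without β-elimination of the C8 oxygen; deprotonating the hydroxyl first makes it a non-leaving alkoxide and excess Me3SiCl at −78 °C traps the enolate on oxygen. Regiochemistry is unambiguous because C9 is the only enolisable position and C10 the only olefin terminus within reach.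

**Step 13**
Reactants: 19 hydroxy acid
Product: 21 (4S,5S,6R,8S,9S,10R)-18-TBS-protected 6,8,11-triol (C11H2OH on C9; trans-decalin; 6-OH equatorial), via tris-borane adduct 20 (not isolated)
Conditions: BH3·THF (5 equiv), THF, 0 °C to rt; then NaOH, H2O2, 0 °C to rt
Reagents that add atoms: hydrogen peroxide, OO
Why: Borane reduces the carboxylic acid (through the acyloxyborane) to C11H2OH and adds syn across C5=C6 with boron on the less substituted C6 (hydroboration–oxidation, oxidation with retention); in the half-chair that keeps the C10 methyl quasi-axial, the reagent should enter opposite the axial C10, C4 and C8 methyls, giving the trans ring fusion and the equatorial C6 alcohol (5S,6R).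

**Step 14**
Reactants: 21 triol
Product: 22 (4S,5S,6R,8S,9R,10R)-18-TBS-protected 6,8-dihydroxy C11 aldehyde
Conditions: TEMPO (cat.), PhI(OAc)2, CH2Cl2, rt
Reagents that add atoms: none
Why: Oxoammonium (TEMPO) oxidation is selective for the primary alcohol over the secondary and tertiary ones; in the trans-decalin the axial C11 and the equatorial C6 oxygen cannot bridge, so no lactol or lactone can divert the aldehyde.

**Step 15**
Reactants: 22 dihydroxy aldehyde
Product: 23 (4S,5S,6R,8S,9R,10R)-18-TBS-protected 6-acetoxy-8-hydroxy C11 aldehyde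
Conditions: Ac2O, pyridine, DMAP (cat.), CH2Cl2, 0 °C to rt
Reagents that add atoms: acetic anhydride, CC(=O)OC(C)=O
Why: DMAP-catalysed acetylation of the only secondary alcohol; the tertiary C8 alcohol is not acylated under these conditions, and every later step is compatible with the acetate.

**Step 16**
Reactants: 23 acetoxy aldehyde
Product: 24 (4S,5S,6R,8S,9R,10R)-18-TBS-protected 6-acetoxy-8-hydroxy C11=C12 vinyl compound
Conditions: Zn, CH2Br2, TiCl4, THF, −40 to 5 °C (pre-formed); then 23, CH2Cl2, rt
Reagents that add atoms: dibromomethane, BrCBr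
Why: Takai–Lombardo methylenation; the non-basic zinc/titanium methylene reagent converts hindered, enolisable aldehydes into terminal olefins without epimerising C9 or provoking retro-aldol cleavage, and it leaves the acetate and silyl ether alone.

**Step 17**
Reactants: 24 vinyl compound; 25 chloroprene (2-chlorobuta-1,3-diene)
Product: 27 18-TBS ether of the target, via B-alkyl-9-BBN 26 (not isolated)
Conditions: 9-BBN-H (2.5 equiv), THF, rt; then aq. K3PO4; 25 (excess), Pd(OAc)2 (cat.), SPhos, THF–H2O, 50 °C
Reagents that add atoms: none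
Why: 9-BBN-H adds anti-Markovnikov to the monosubstituted olefin (boron on C12), and B-alkyl Suzuki–Miyaura coupling with the alkenyl chloride (oxidative addition to zerovalent palladium, base-assisted transmetalation, reductive elimination) forms C12–C13 and delivers the 2-substituted butadiene; aqueous base destroys excess B–H before the diene partner is added, and the acetate tolerates K3PO4.

**Step 18**
Reactants: 27 silyl ether
Product: 28 CNP0312185.2, (4S,5S,6R,8S,9R,10R)-6-acetoxy-labda-13(16),14-diene-8,18-diol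
Conditions: HF·pyridine, pyridine, THF, 0 °C to rt
Reagents that add atoms: none
Why: Buffered fluoride cleavage of the primary silyl ether; the conditions avoid acetyl migration, dehydration of the tertiary alcohol and damage to the diene.

**Compound list**
1 | methyl 2-oxocyclohexane-1-carboxylate | COC(=O)C1CCCCC1=O | starting material
2 | D-valine tert-butyl ester, tert-butyl (2R)-2-amino-3-methylbutanoate | CC(C)[C@@H](N)C(=O)OC(C)(C)C | starting material
3 | methyl 2-{[(2R)-1-tert-butoxy-3-methyl-1-oxobutan-2-yl]amino}cyclohex-1-ene-1-carboxylate | COC(=O)C1=C(N[C@H](C(C)C)C(=O)OC(C)(C)C)CCCC1 | intermediate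
4 | methyl (1S)-2-{[(2R)-1-tert-butoxy-3-methyl-1-oxobutan-2-yl]imino}-1-methylcyclohexane-1-carboxylate | COC(=O)[C@@]1(C)CCCCC1=N[C@H](C(C)C)C(=O)OC(C)(C)C | intermediate
5 | methyl (1S)-1-methyl-2-oxocyclohexane-1-carboxylate | COC(=O)[C@@]1(C)CCCCC1=O | intermediate
6 | methyl (1S)-1,3-dimethyl-2-oxocyclohexane-1-carboxylate (C3 epimers) | COC(=O)[C@@]1(C)CCCC(C)C1=O | intermediate
7 | methyl (1S)-1,3-dimethyl-2-(trifluoromethanesulfonyloxy)cyclohex-2-ene-1-carboxylate | COC(=O)[C@@]1(C)CCCC(C)=C1OS(=O)(=O)C(F)(F)F | intermediate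
8 | (6R)-6-(hydroxymethyl)-2,6-dimethylcyclohex-1-en-1-yl trifluoromethanesulfonate | OC[C@@]1(C)CCCC(C)=C1OS(=O)(=O)C(F)(F)F | intermediate
9 | (6R)-6-[(tert-butyldimethylsilyloxy)methyl]-2,6-dimethylcyclohex-1-en-1-yl trifluoromethanesulfonate | CC(C)(C)[Si](C)(C)OC[C@@]1(C)CCCC(C)=C1OS(=O)(=O)C(F)(F)F | intermediate
10 | (6S)-6-[(tert-butyldimethylsilyloxy)methyl]-2,6-dimethylcyclohex-1-ene-1-carbaldehyde | CC(C)(C)[Si](C)(C)OC[C@@]1(C)CCCC(C)=C1C=O | intermediate
11 | 2-methylallylmagnesium chloride | C=C(C)C[Mg]Cl | starting material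
12 | (1R)-1-[(6S)-6-[(tert-butyldimethylsilyloxy)methyl]-2,6-dimethylcyclohex-1-en-1-yl]-3-methylbut-3-en-1-ol | C=C(C)C[C@@H](O)C1=C(C)CCC[C@]1(C)CO[Si](C)(C)C(C)(C)C | intermediate
13 | (4R)-4-hydroxy-4-[(6S)-6-[(tert-butyldimethylsilyloxy)methyl]-2,6-dimethylcyclohex-1-en-1-yl]butan-2-one | CC(=O)C[C@@H](O)C1=C(C)CCC[C@]1(C)CO[Si](C)(C)C(C)(C)C | intermediate
14 | bromoacetyl bromide | BrCC(Br)=O | starting material
15 | (1R)-3-oxo-1-[(6S)-6-[(tert-butyldimethylsilyloxy)methyl]-2,6-dimethylcyclohex-1-en-1-yl]butyl bromoacetate | CC(=O)C[C@@H](OC(=O)CBr)C1=C(C)CCC[C@]1(C)CO[Si](C)(C)C(C)(C)C | intermediate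
16 | (4S,6R)-4-hydroxy-4-methyl-6-[(6S)-6-[(tert-butyldimethylsilyloxy)methyl]-2,6-dimethylcyclohex-1-en-1-yl]oxan-2-one | O=C1C[C@@](C)(O)C[C@@H](O1)C2=C(C)CCC[C@]2(C)CO[Si](C)(C)C(C)(C)C | intermediate
17 | bis(trimethylsilyl) ketene acetal of 16 (Me3SiO on C11 and on C8) | C[Si](C)(C)OC1=C[C@@](C)(O[Si](C)(C)C)C[C@@H](O1)C2=C(C)CCC[C@]2(C)CO[Si](C)(C)C(C)(C)C | intermediate
18 | trimethylsilyl ester, C8 trimethylsilyl ether of 19 | C[Si](C)(C)OC(=O)[C@@H]1[C@]2(C)CCC[C@](C)(CO[Si](C)(C)C(C)(C)C)C2=CC[C@]1(C)O[Si](C)(C)C | intermediate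
19 | (1R,2S,5S,8aS)-5-[(tert-butyldimethylsilyloxy)methyl]-2-hydroxy-2,5,8a-trimethyl-1,2,3,5,6,7,8,8a-octahydronaphthalene-1-carboxylic acid | O=C(O)[C@@H]1[C@]2(C)CCC[C@](C)(CO[Si](C)(C)C(C)(C)C)C2=CC[C@]1(C)O | intermediate
20 | borane adduct before oxidation (idealised: C6–BH2, O8–BH2, O11–BH2) | BOC[C@@H]1[C@]2(C)CCC[C@](C)(CO[Si](C)(C)C(C)(C)C)[C@H]2[C@H](B)C[C@]1(C)OB | intermediate
21 | (4S,5S,6R,8S,9S,10R)-18-TBS-protected 6,8,11-triol | OC[C@@H]1[C@]2(C)CCC[C@](C)(CO[Si](C)(C)C(C)(C)C)[C@H]2[C@H](O)C[C@]1(C)O | intermediate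
22 | (4S,5S,6R,8S,9R,10R)-18-TBS-protected 6,8-dihydroxy C11 aldehyde | O=C[C@@H]1[C@]2(C)CCC[C@](C)(CO[Si](C)(C)C(C)(C)C)[C@H]2[C@H](O)C[C@]1(C)O | intermediate
23 | (4S,5S,6R,8S,9R,10R)-18-TBS-protected 6-acetoxy-8-hydroxy C11 aldehyde | O=C[C@@H]1[C@]2(C)CCC[C@](C)(CO[Si](C)(C)C(C)(C)C)[C@H]2[C@H](OC(C)=O)C[C@]1(C)O | intermediate
24 | (4S,5S,6R,8S,9R,10R)-18-TBS-protected 6-acetoxy-8-hydroxy C11=C12 vinyl compound | C=C[C@@H]1[C@]2(C)CCC[C@](C)(CO[Si](C)(C)C(C)(C)C)[C@H]2[C@H](OC(C)=O)C[C@]1(C)O | intermediate
25 | chloroprene, 2-chlorobuta-1,3-diene | C=CC(Cl)=C | starting material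
26 | B-alkyl-9-BBN (boron on C12 of 24) | B1(C2CCCC1CCC2)CC[C@@H]1[C@]2(C)CCC[C@](C)(CO[Si](C)(C)C(C)(C)C)[C@H]2[C@H](OC(C)=O)C[C@]1(C)O | intermediate
27 | 18-TBS ether of the target | C=CC(=C)CC[C@@H]1[C@]2(C)CCC[C@](C)(CO[Si](C)(C)C(C)(C)C)[C@H]2[C@H](OC(C)=O)C[C@]1(C)O | intermediate
28 | CNP0312185.2, (4S,5S,6R,8S,9R,10R)-6-acetoxy-labda-13(16),14-diene-8,18-diol | C=CC(=C)CC[C@@H]1[C@]2(C)CCC[C@](C)(CO)[C@H]2[C@H](OC(C)=O)C[C@]1(C)O | target

**Step count**
Total: 18 steps. Longest linear sequence: 18 steps (1 to 28; compounds 2, 11, 14 and 25 are purchased).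

**Steps most likely to fail**

Step 12. The rearrangement may be slow because it forms a quaternary carbon at a tetrasubstituted olefin terminus and builds the C17/C20 1,3-diaxial methyl pair in the boat; slow rearrangement leaves time for β-elimination of the C8 oxygen, carbon silylation or thermal breakdown of the ketene acetal. The fallback sets out from 12 and comes back at 19; it removes the C8 oxygen from the lactone and adds it after ring contraction. Alkoxide-directed lithiation of the methallyl CH3 of 12 (n-BuLi, TMEDA) and carboxylation with CO2 would give the δ-hydroxy acid F1, which is closed (EDC, DMAP) to the 4-methylidene lactone F2. Ireland–Claisen rearrangement of its silyl ketene acetal F3 (LiN(iPr)2, Me3SiCl; toluene, heat) would give, through silyl ester F4, the β,γ-unsaturated acid F5 by the same bridged boat. Mukaiyama hydration (Co(acac)2, PhSiH3, O2) of the 1,1-disubstituted olefin, with the C8 radical taking oxygen on the face away from the axial C10 methyl, returns to 19.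

Step 13. Borane may add through the alternative half-chair (ring A flipped, C10 methyl quasi-equatorial), whose open face leads to the cis ring fusion; facial selectivity is therefore uncertain. The fallback sets out from 19 and comes back at 23; it replaces kinetic facial control by equilibration at C5. LiAlH4 reduces 19 to diol F6, and 2,2-dimethoxypropane with PPTS ties O8 and O11 as acetonide F7. Hydroboration–oxidation (BH3·THF; NaOH, H2O2) then needs no facial control and gives the C6 alcohols F8. Dess–Martin oxidation followed by DBU equilibration at C5, now α to the ketone, should give the trans-fused 6-ketone F9. Dissolving-metal reduction (Li, NH3, t-BuOH) gives the equatorial alcohol F10, acetylation gives F11, aqueous AcOH removes the acetonide to give diol F12, and Dess–Martin oxidation of its only oxidisable alcohol re-enters at 23, so step 14 is not needed.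

Step 8. Addition to an aldehyde flanked by two fully substituted carbons may be slow with the bulky borane and may lose face selectivity on warming. The fallback sets out from 10 and comes back at 12; it sets C6 by ketone reduction instead of C–C bond formation. Grignard reagent 11 is added to 10 without chiral control to give the epimeric alcohols F13, and Dess–Martin oxidation gives the β,γ-unsaturated ketone F14. Corey–Bakshi–Shibata reduction ((S)-Me-CBS oxazaborolidine, catecholborane, −78 °C), with the cyclohexenyl group as the large substituent, gives the (R)-alcohol 12.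

**Further compounds**
F1 | step 12 | (5R)-5-hydroxy-3-methylidene-5-[(6S)-6-[(tert-butyldimethylsilyloxy)methyl]-2,6-dimethylcyclohex-1-en-1-yl]pentanoic acid | OC(=O)CC(=C)C[C@@H](O)C1=C(C)CCC[C@]1(C)CO[Si](C)(C)C(C)(C)C
F2 | step 12 | (6R)-4-methylidene-6-[(6S)-6-[(tert-butyldimethylsilyloxy)methyl]-2,6-dimethylcyclohex-1-en-1-yl]oxan-2-one | O=C1CC(=C)C[C@@H](O1)C2=C(C)CCC[C@]2(C)CO[Si](C)(C)C(C)(C)C
F3 | step 12 | trimethylsilyl ketene acetal of F2 | C[Si](C)(C)OC1=CC(=C)C[C@@H](O1)C2=C(C)CCC[C@]2(C)CO[Si](C)(C)C(C)(C)C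
F4 | step 12 | trimethylsilyl ester of F5 | C[Si](C)(C)OC(=O)[C@@H]1[C@]2(C)CCC[C@](C)(CO[Si](C)(C)C(C)(C)C)C2=CCC1=C
F5 | step 12 | 8(17)-methylidene analogue of 19 (C8=C17 in place of the C8 carbinol) | O=C(O)[C@@H]1[C@]2(C)CCC[C@](C)(CO[Si](C)(C)C(C)(C)C)C2=CCC1=C
F6 | step 13 | 8,11-diol from reduction of 19 (C5=C6 retained) | OC[C@@H]1[C@]2(C)CCC[C@](C)(CO[Si](C)(C)C(C)(C)C)C2=CC[C@]1(C)O
F7 | step 13 | O8,O11-acetonide of F6 | CC1(C)OC[C@@H]2[C@]3(C)CCC[C@](C)(CO[Si](C)(C)C(C)(C)C)C3=CC[C@]2(C)O1
F8 | step 13 | C6 alcohols from F7 (C5 and C6 configuration open) | CC1(C)OC[C@@H]2[C@]3(C)CCC[C@](C)(CO[Si](C)(C)C(C)(C)C)C3C(O)C[C@]2(C)O1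
F9 | step 13 | trans-fused 6-ketone acetonide | CC1(C)OC[C@@H]2[C@]3(C)CCC[C@](C)(CO[Si](C)(C)C(C)(C)C)[C@H]3C(=O)C[C@]2(C)O1
F10 | step 13 | equatorial 6-alcohol acetonide | CC1(C)OC[C@@H]2[C@]3(C)CCC[C@](C)(CO[Si](C)(C)C(C)(C)C)[C@H]3[C@H](O)C[C@]2(C)O1
F11 | step 13 | 6-acetate acetonide | CC1(C)OC[C@@H]2[C@]3(C)CCC[C@](C)(CO[Si](C)(C)C(C)(C)C)[C@H]3[C@H](OC(C)=O)C[C@]2(C)O1
F12 | step 13 | 6-acetoxy-8,11-diol | OC[C@@H]1[C@]2(C)CCC[C@](C)(CO[Si](C)(C)C(C)(C)C)[C@H]2[C@H](OC(C)=O)C[C@]1(C)O
F13 | step 8 | 1-[(6S)-6-[(tert-butyldimethylsilyloxy)methyl]-2,6-dimethylcyclohex-1-en-1-yl]-3-methylbut-3-en-1-ol (both C1 epimers) | C=C(C)CC(O)C1=C(C)CCC[C@]1(C)CO[Si](C)(C)C(C)(C)C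
F14 | step 8 | 1-[(6S)-6-[(tert-butyldimethylsilyloxy)methyl]-2,6-dimethylcyclohex-1-en-1-yl]-3-methylbut-3-en-1-one | C=C(C)CC(=O)C1=C(C)CCC[C@]1(C)CO[Si](C)(C)C(C)(C)C
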